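Add the product to the substrate found in a late reading and a piece of the substrate charged is left over, unaccounted for. Here are the flasks, the earlier runs and the questions.

| setting | dusk | spring | winter | zeta | theta | eta |
|---|---|---|---|---|---|---|
| substrate | 0.42 M | 0.93 M | 0.62 M | 0.62 M | 0.62 M | 0.62 M |
| partner | 1.86 M | 1.86 M | 1.86 M | 1.86 M | 1.86 M | 1.86 M |
| protic impurity | 0.124 M | 0.124 M | 0.124 M | 0.124 M | 0.124 M | 0.124 M |
| free catalyst | 74 mM | 74 mM | 37 mM | 74 mM | 74 mM | 74 mM |
| temperature | −45 °C | −30 °C | −45 °C | −20 °C |  | −40 °C |
| remark | run made earlier | run made earlier | run made earlier |  | at −20 °C until 10 h, from then on at −40 °C |  |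
| time |  |  |  | 20 h | 20 h | 20 h |

- dusk (time / h: product / %, substrate / %): 6.00: 0.2, 97.3; 10.0: 0, 94.7; 15.0: 0, 92.7; 20.0: 0.6, 90.6; 30.0: 1.4, 88.6; 48.0: 1.5, 86.0; 96.0: 5.8, 79.2
- spring (time / h: product / %, substrate / %): 3.00: 0, 94.1; 5.00: 0.5, 92.3; 6.00: 1.1, 92.5; 10.0: 3.1, 89.8; 15.0: 5.6, 87.9; 25.0: 8.6, 84.1; 40.0: 14.1, 78.7
- winter (time / h: product / %, substrate / %): 15.0: 0, 96.6; 30.0: 0.4, 95.5; 48.0: 1.0, 93.3; 72.0: 1.1, 92.9; 96.0: 2.0, 93.2

(readings scatter by 0.5 percentage points)

- the best flask by amount of product, in percent of the substrate charged; "all alike" if 1.5 percentage points covers them all (zeta / theta / eta / all alike)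
- amount of product at the end, in percent of the substrate charged, zeta
- amount of product at the end, in percent of the substrate charged, theta
- amount of product at the end, in percent of the substrate charged, eta

We set that leftover from each run's last reading against the free catalyst charged:

- dusk, 96.0 h: leftover 63.0 mM against 74 mM of catalyst, share 85.1%
- spring, 40.0 h: leftover 67.0 mM against 74 mM of catalyst, share 90.5%
- winter, 96.0 h: leftover 29.8 mM against 37 mM of catalyst, share 80.4%

Read down the leftover column. Winter has half the catalyst of dusk at the same temperature, though more substrate, and about half the leftover. Spring, which is also warmer, holds more than twice the substrate of dusk with the same catalyst, yet its leftover is close to dusk's. So the leftover follows the catalyst, and we read it as substrate sitting on catalyst, the catalyst's resting state. Read the share column: the held share, meaning leftover substrate over catalyst charged, lies between 80.4% and 90.5% in these runs, and these are readings with their scatter.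

If product comes from held catalyst, then product per hour is held catalyst times a release rate. The last two readings of each run give, with their scatter, 0.0509 h⁻¹ for spring and 0.00597 h⁻¹ for dusk. Keeping the same factor per degree, we reckon 0.213 h⁻¹ at −20 °C and 0.0122 h⁻¹ at −40 °C. Holding the spring share, the highest of our readings, from the first hour, we commit to 45.9% for zeta, 24.3% for theta and 2.64% for eta, so zeta is our best flask.

The forecast also names zeta, but lower than ours at 36%, 19.5% and 1.5%, on the ground that “substrate slowly binds catalyst to form a resting intermediate, which then turns over”.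

The flasks give zeta as the best, with 37.4% for zeta, 20.0% for theta and 1.48% for eta.

    substrate + free catalyst → catalyst intermediate A (k = 4.30 × 10⁻⁴ L mol⁻¹ s⁻¹, Ea = 55.0 kJ mol⁻¹)
    catalyst intermediate B → free catalyst + product (k = 0.0210 s⁻¹, Ea = 71.0 kJ mol⁻¹)
    partner + protic impurity → quenched reagent (k = 2.20 × 10⁻⁴ L mol⁻¹ s⁻¹, Ea = 57.0 kJ mol⁻¹)
    partner + catalyst intermediate A ⇌ catalyst intermediate B (K = 13.0 L mol⁻¹, k = 3.70 × 10⁻⁵ L mol⁻¹ s⁻¹, Ea = 73.0 kJ mol⁻¹, ΔH = −8.00 kJ mol⁻¹)
    (constants at −20 °C)

At 20.0 h the held share in zeta is 72.8%, lower than the 90.5% read in the spring run and carried over, and our 45.9% stands above the 37.4% found. At 20.0 h none of the three flasks is at rest. At 200 h zeta reaches >99.9% product, with 0% substrate left and its free catalyst back at >99.9%. Theta at that time has 39.2% product and still a held share of 84.0%. Eta has 22.5% product, with a held share of 86.5%.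

(The data stem from a simulated flask for substances that don't exist, and the scatter is random.)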